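**Retrosynthetic overview**
- Feature: C4 is a doubly benzylic CH on C4a, and C4a lies between C8a (bearing O1) and C5 (bearing OH). The benzo ring of the chroman is therefore a 2-substituted resorcinol with two interchangeable oxygens, and its ortho-quinone methide (exocyclic C4 carrying the naphthyl) lacks only the C3–C2 unit of the pyran ring.
- Last disconnection: C2–CH3, back to a 2-ethoxy acetal; methyl is added to the chromanyl oxocarbenium ion trans to the C4 naphthyl group.
- Key disconnection: C3–C4 and O1–C2, back to the resorcinol quinone methide and ethyl vinyl ether, joined by an enantioselective oxa-[4+2] under a chiral phosphoric acid.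
- The quinone methide precursor (a diaryl carbinol) comes from 4-lithio-1,8-dimethoxynaphthalene and bis-silylated 2,6-dihydroxybenzaldehyde.
- Ring order: the naphthalene and resorcinol rings are bought; the pyran ring is the only ring built, in the cycloaddition.

Key step: step 6

Assumption (chemistry): the absolute sense of induction of the phosphoric acid, and of the chiral vinyl ether in the first fallback, cannot be predicted with certainty for this substrate. The (R)-catalyst is written as the one giving 4S; the antipode is taken if a test run shows the opposite sense. The auxiliary enantiomer that leads to 4S is assigned by a test run.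

**Route**

Step 1
Reactants: 1 naphthalene-1,8-diol
Product: 2 1,8-dimethoxynaphthalene
Conditions: MeI (3 equiv), K2CO3 (4 equiv), acetone, reflux
Reagents that add atoms: iodomethane, CI
Why: Williamson ether synthesis, in which carbonate deprotonates each phenol in turn and the phenoxide displaces iodide from iodomethane; excess reagent and reflux drive the slower second alkylation of the hydrogen-bonded peri-hydroxy ether, and no stereocentre is involved.

Step 2
Reactants: 2 1,8-dimethoxynaphthalene
Product: 3 4-bromo-1,8-dimethoxynaphthalene
Conditions: N-bromosuccinimide (1.0 equiv), MeCN, 0 °C to rt, dark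
Reagents that add atoms: N-bromosuccinimide, O=C1CCC(=O)N1Br
Why: Electrophilic aromatic bromination, in which each methoxy group activates its own ring and directs to the para (alpha-naphthyl) carbon C4 rather than the ortho (beta) carbon C2; one equivalent of reagent at low temperature should stop at the monobromide.

Step 3
Reactants: 4 2,6-dihydroxybenzaldehyde
Product: 5 2,6-bis{[tert-butyl(dimethyl)silyl]oxy}benzaldehyde
Conditions: TBSCl (2.5 equiv), imidazole (5 equiv), DMF, rt
Reagents that add atoms: tert-butyldimethylsilyl chloride, CC(C)(C)[Si](C)(C)Cl
Why: Imidazole-promoted silyl ether formation on both phenols masks the acidic protons that would quench the aryllithium of step 4 and leaves the aldehyde free; no stereocentre is formed.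

Step 4
Reactants: 3 4-bromo-1,8-dimethoxynaphthalene; 5 2,6-bis{[tert-butyl(dimethyl)silyl]oxy}benzaldehyde
Product: 7 (2,6-bis{[tert-butyl(dimethyl)silyl]oxy}phenyl)(4,5-dimethoxynaphthalen-1-yl)methanol (racemic), via (4,5-dimethoxynaphthalen-1-yl)lithium 6 (not isolated)
Conditions: n-BuLi (1.0 equiv), THF, −78 °C; then 5 (0.95 equiv), THF, −78 °C; AcOH (1.2 equiv), −78 °C, then warm to rt
Reagents that add atoms: none
Why: Bromine–lithium exchange followed by 1,2-addition of aryllithium 6 to the non-enolisable aldehyde forges the future C4–naphthyl bond; the carbinol centre is formed racemic on purpose (it is flattened in step 6), and the cold acetic acid quench protonates the alkoxide before phenol-to-carbinol silyl migration can set in.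

Step 5
Reactants: 7 (2,6-bis{[tert-butyl(dimethyl)silyl]oxy}phenyl)(4,5-dimethoxynaphthalen-1-yl)methanol
Product: 8 2-[(4,5-dimethoxynaphthalen-1-yl)(hydroxy)methyl]benzene-1,3-diol (racemic)
Conditions: Bu4NF (2.5 equiv), AcOH (2.5 equiv), THF, 0 °C; rapid filtration through Et3N-deactivated silica, used promptly
Reagents that add atoms: none
Why: Fluoride cleavage of the aryl silyl ethers, buffered with acetic acid so that each liberated phenoxide is protonated at once and cannot expel the benzylic oxygen to a quinone methide; a silyl group that had migrated to the carbinol oxygen is removed by the same reagent, and the carbinol centre stays racemic.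

Step 6
Reactants: 8 2-[(4,5-dimethoxynaphthalen-1-yl)(hydroxy)methyl]benzene-1,3-diol; 9 ethyl vinyl ether
Product: 11 (2R,4S)-4-(4,5-dimethoxynaphthalen-1-yl)-2-ethoxychroman-5-ol (2,4-cis acetal), via ortho-quinone methide 10 (not isolated)
Conditions: (R)-3,3'-bis(2,4,6-triisopropylphenyl)-1,1'-binaphthyl-2,2'-diyl hydrogen phosphate (10 mol %), 9 (5 equiv), 5 Å molecular sieves, toluene, −20 °C
Reagents that add atoms: none
Why: The phosphoric acid protonates the doubly activated benzylic hydroxyl of 8 and, after loss of water, stays hydrogen-bonded to the carbonyl oxygen and the remaining phenol of quinone methide 10, so both enantiomers of the carbinol converge on one planar, catalyst-bound heterodiene. The nucleophilic CH2 terminus of the vinyl ether attacks the exocyclic carbon (future C4) and the ethoxy-stabilised cation is captured by the quinone methide oxygen, an asynchronous inverse-electron-demand oxa-[4+2]; the closest known type is the chiral phosphoric acid catalysed cycloaddition of in situ ortho-quinone methides from ortho-hydroxybenzhydrols with enamides, vinyl ethers and styrenes. The pyran ring is the only ring closed, by [4+2] cycloaddition that forms C3–C4 and O1–C2 across the O=C–C=C unit of 10. C4 (S) is set by the chiral phosphate, whose 3,3'-aryl groups block one face of the bound quinone methide; C2 arises from endo approach of the ethoxy group (cis acetal) and is of no consequence because it is erased in step 7. The step needs enantiofacial selectivity at C4 and head-to-tail regiochemistry: the latter follows from the polarity of the vinyl ether (its oxygen-bearing carbon bonds to the quinone methide oxygen), and no choice between the phenols arises because both resorcinol oxygens give the same quinone methide and the same product. The para-methoxy group of the naphthyl ring stabilises the cationic character at C4, so 10 forms at low temperature, where the uncatalysed background reaction and self-condensation are slow.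

Step 7
Reactants: 11 (2R,4S)-4-(4,5-dimethoxynaphthalen-1-yl)-2-ethoxychroman-5-ol
Product: 13 cladonaphchrom A [(2R,4S)-4-(4,5-dimethoxynaphthalen-1-yl)-2-methylchroman-5-ol], via chromanyl oxocarbenium ion 12 (not isolated)
Conditions: AlMe3 (5 equiv, 2 M in toluene), CH2Cl2, −78 °C to 0 °C; aq. potassium sodium tartrate work-up
Reagents that add atoms: trimethylaluminium, C[Al](C)C
Why: Lewis-acid-mediated substitution of a cyclic O,O-acetal by an organoaluminium reagent, in which the first equivalent of AlMe3 turns the phenol into its dimethylaluminium phenoxide, further AlMe3 complexes the more basic exocyclic ethoxy oxygen and ionises C2 to oxocarbenium ion 12, and methyl is delivered to C2 on the face opposite the C4 naphthyl group (held pseudoaxial by peri strain with the C5 oxygen, so that syn attack would be 1,3-diaxial), which should set C2 as R and give the 2,4-trans chroman with C4 untouched.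

**Compound list**

1 | naphthalene-1,8-diol | Oc1cccc2cccc(O)c12 | starting material
2 | 1,8-dimethoxynaphthalene | COc1cccc2cccc(OC)c12 | intermediate
3 | 4-bromo-1,8-dimethoxynaphthalene | COc1cccc2c(Br)ccc(OC)c12 | intermediate
4 | 2,6-dihydroxybenzaldehyde | O=Cc1c(O)cccc1O | starting material
5 | 2,6-bis{[tert-butyl(dimethyl)silyl]oxy}benzaldehyde | O=Cc1c(O[Si](C)(C)C(C)(C)C)cccc1O[Si](C)(C)C(C)(C)C | intermediate
6 | (4,5-dimethoxynaphthalen-1-yl)lithium (formed in the flask) | COc1cccc2c([Li])ccc(OC)c12 | intermediate
7 | (2,6-bis{[tert-butyl(dimethyl)silyl]oxy}phenyl)(4,5-dimethoxynaphthalen-1-yl)methanol, racemic | COc1cccc2c(C(O)c3c(O[Si](C)(C)C(C)(C)C)cccc3O[Si](C)(C)C(C)(C)C)ccc(OC)c12 | intermediate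
8 | 2-[(4,5-dimethoxynaphthalen-1-yl)(hydroxy)methyl]benzene-1,3-diol, racemic | COc1cccc2c(C(O)c3c(O)cccc3O)ccc(OC)c12 | intermediate
9 | ethyl vinyl ether | C=COCC | starting material
10 | 2-[(4,5-dimethoxynaphthalen-1-yl)methylidene]-3-hydroxycyclohexa-3,5-dien-1-one, ortho-quinone methide (formed in the flask) | COc1cccc2c(C=C3C(=O)C=CC=C3O)ccc(OC)c12 | intermediate
11 | (2R,4S)-4-(4,5-dimethoxynaphthalen-1-yl)-2-ethoxychroman-5-ol | COc1cccc2c([C@@H]3C[C@H](OCC)Oc4cccc(O)c43)ccc(OC)c12 | intermediate
12 | (4S)-5-[(dimethylalumanyl)oxy]-4-(4,5-dimethoxynaphthalen-1-yl)-3,4-dihydrochromenylium, oxocarbenium ion (formed in the flask) | COc1cccc2c([C@@H]3CC=[O+]c4cccc(O[Al](C)C)c43)ccc(OC)c12 | intermediate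
13 | cladonaphchrom A, (2R,4S)-4-(4,5-dimethoxynaphthalen-1-yl)-2-methylchroman-5-ol | COc1cccc2c([C@@H]3C[C@@H](C)Oc4cccc(O)c43)ccc(OC)c12 | target

**Summary**

Total step count: 7. Longest linear sequence: 6 steps (steps 1, 2, 4, 5, 6, 7 from naphthalene-1,8-diol); the aldehyde branch joins at step 4 after one step.

**Steps most likely to fail**

1. Step 6. The chiral phosphate may discriminate the two faces of the hindered, doubly ortho-oxygenated quinone methide poorly. The quinone methide may also be consumed by Friedel–Crafts self-condensation with the electron-rich resorcinol ring, and the acid may use up vinyl ether by addition of the phenol (a stray 1-ethoxyethyl ether on the phenol would be cleared with catalytic pyridinium tosylate in ethanol, which leaves the ethyl acetal unchanged). Fallback, from auxiliary control instead of catalyst control, setting out from carbinol 8 and returning at target 13: commercial trans-2-phenylcyclohexanol (the enantiomer that delivers the (4S)-chroman) is vinylated by transetherification with ethyl vinyl ether 9 (Hg(OAc)2 cat., reflux) to [(trans-2-phenylcyclohexyl)oxy]ethene F1. Carbinol 8 and F1 with achiral diphenyl phosphate (10 mol %) and 5 Å sieves in toluene at −20 °C should pass through the same quinone methide 10 to (2R,4S)-4-(4,5-dimethoxynaphthalen-1-yl)-2-[(trans-2-phenylcyclohexyl)oxy]chroman-5-ol F2, the phenyl-shielded face of the enol ether dictating the approach (auxiliary-controlled diastereoselective quinone methide cycloaddition). The C4 epimers are now diastereomers and can be separated by chromatography. F2 under the conditions of step 7 should give 13 with release of the auxiliary alcohol for re-use.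

2. Step 7. Ionisation may take the endocyclic path (loss of the phenoxide, ring opening), the oxocarbenium ion may lose a C3 proton to a 4H-chromene, or facial bias in the methyl transfer may be insufficient. Fallback, which forms O1–C2 last instead of C2–CH3, setting out from acetal 11 and returning at 13: hydrolysis (AcOH, H2O, THF, 40 °C) gives the lactol (4S)-4-(4,5-dimethoxynaphthalen-1-yl)chromane-2,5-diol F3. Wittig methylenation of its open hydroxy-aldehyde form (Ph3PCH3Br, KN(SiMe3)2, excess to cover both phenoxides, THF, 0 °C to rt) gives 2-[(1S)-1-(4,5-dimethoxynaphthalen-1-yl)but-3-en-1-yl]benzene-1,3-diol F4. Markovnikov intramolecular hydroalkoxylation (AgOTf 5 mol %, 1,2-dichloroethane, 60 °C; oxymercuration with Hg(OAc)2 then NaBH4 as the alternative) closes the pyran ring 6-exo by attack of a phenol oxygen on the internal alkene carbon. Either phenol gives the same chroman, and a chair-like closure with the naphthyl pseudoaxial and the new methyl equatorial should favour the 2,4-trans isomer 13; any cis isomer is removed by chromatography.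

3. Step 4. The lithium alkoxide may take a silyl group from a neighbouring phenol oxygen and eliminate silanolate to a quinone methide that captures a second aryllithium, or addition to the doubly flanked aldehyde may be sluggish. Fallback without protecting groups, setting out from bromide 3 and aldehyde 4 and returning at carbinol 8 (steps 3 and 5 are bypassed): bromide 3 with Mg turnings (I2 initiation, THF, reflux) gives (4,5-dimethoxynaphthalen-1-yl)magnesium bromide F5. Addition of 4 to F5 (3.3 equiv) in THF at 0 °C lets two equivalents deprotonate the phenols and the third add to the aldehyde of the magnesium bis-phenoxide. Aqueous NH4Cl work-up should give 8 directly, and the 1,8-dimethoxynaphthalene 2 returned by the two sacrificed equivalents is recovered and re-brominated.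

**Further compounds**

F1 | step 6 | [(trans-2-phenylcyclohexyl)oxy]ethene (one enantiomer; auxiliary stereochemistry not shown here or in F2) | C=COC1CCCCC1c1ccccc1
F2 | step 6 | (2R,4S)-4-(4,5-dimethoxynaphthalen-1-yl)-2-[(trans-2-phenylcyclohexyl)oxy]chroman-5-ol | COc1cccc2c([C@@H]3C[C@H](OC5CCCCC5c6ccccc6)Oc4cccc(O)c43)ccc(OC)c12
F3 | step 7 | (4S)-4-(4,5-dimethoxynaphthalen-1-yl)chromane-2,5-diol | COc1cccc2c([C@@H]3CC(O)Oc4cccc(O)c43)ccc(OC)c12
F4 | step 7 | 2-[(1S)-1-(4,5-dimethoxynaphthalen-1-yl)but-3-en-1-yl]benzene-1,3-diol | COc1cccc2c([C@H](CC=C)c3c(O)cccc3O)ccc(OC)c12
F5 | step 4 | (4,5-dimethoxynaphthalen-1-yl)magnesium bromide | COc1cccc2c([Mg]Br)ccc(OC)c12
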